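**Strategy.** Everything rests on opening the cyclohexane ring that carries the spiro-lactone carbon. Its CH2–CH2 bond and the bond from the quaternary bicyclo[2.2.2]octane carbon to the neighbouring ring-fusion CH are both made in one intramolecular Diels–Alder reaction. The key step exploits the cage: the exocyclic methylene on the two-carbon CH2 bridge and the side chain on the adjacent quaternary carbon of the ketone bridge flank the same bridgehead, so a 2-silyloxy-1,3-diene on that chain closes the cyclopentane and the cyclohexene together and fixes both ring-fusion stereocentres. The precursor is a lactone-fused methylene-bicyclooctanone bearing a silyl dienol ether side chain; the enol ether left behind steers the spiro-lactone annulation.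

Key step: step 16

**Assumptions and conventions.**
- Compounds 1, 7, 16 and 17 are taken as commercial.
- In the bicyclo[2.2.2]octane intermediates the three bridges are called the methylene bridge (C–OMe, C=O or C=CH2 plus its CH/CH2), the ketone bridge (C=O plus the quaternary C–Me) and the lactone bridge (CH–C(=O)O plus CH–B or CH–O).
- The CH formed in step 4, the carbinol in 19 and the sulfur-bearing carbon from 18 are carried as mixtures of epimers; all three are erased later.

**Route**

Step 1
Reactants: 1 4-methoxy-2,3,6-trimethylphenol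
Product: 2 4,4-dimethoxy-2,3,6-trimethylcyclohexa-2,5-dien-1-one
Conditions: PhI(OAc)2, MeOH, 0 °C
Reagents that add atoms: methanol, CO
Why: Oxidative dearomatization of a para-methoxyphenol to the quinone monoketal, methanol trapping the phenoxonium ion at the methoxy-bearing carbon; no stereocenter is formed.

Step 2
Reactants: 2 quinone monoketal
Product: 3 allyl 4,4-dimethoxy-2,6-dimethyl-3-methylidenecyclohexa-1,5-dien-1-yl carbonate
Conditions: LiN(i-Pr)2, TMEDA, THF, −78 °C; then allyl chloroformate
Reagents that add atoms: allyl chloroformate, C=CCOC(Cl)=O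
Why: Vinylogous (gamma) deprotonation of the 3-methyl group is the only enolization open to this cross-conjugated dienone, and O-acylation of the extended enolate gives the achiral allyl enol carbonate.

Step 3
Reactants: 3 allyl enol carbonate
Product: 4 (6R)-6-allyl-4,4-dimethoxy-2,6-dimethyl-5-methylidenecyclohex-2-en-1-one
Conditions: Pd2(dba)3 (2.5 mol %), (S)-t-Bu-PHOX (6 mol %), toluene, 30 °C
Reagents that add atoms: none
Why: Decarboxylative asymmetric Tsuji allylation of a cyclic enol carbonate, the palladium enolate being allylated at its alpha carbon; the phosphinooxazoline ligand sets the quaternary methyl/allyl stereocenter, the only one set by catalysis (the (S)-ligand is chosen by analogy with 2-methylcyclohexanone enol carbonates, where the same spatial sense corresponds to 6R here).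

Step 4
Reactants: 4 allyl methylidene enone
Product: 5 (6R)-5-(hydroxymethyl)-6-(3-hydroxypropyl)-4,4-dimethoxy-2,6-dimethylcyclohex-2-en-1-one (both C5 epimers)
Conditions: 9-BBN (3 equiv), THF, 0 to 40 °C; then NaBO3·4H2O, H2O, rt
Reagents that add atoms: sodium perborate, [Na+].[O-]B1OO1
Why: Anti-Markovnikov hydroboration–oxidation of both terminal alkenes, the trisubstituted enone alkene and the hindered ketone being left alone; the new CH is uncontrolled and becomes sp2 again in step 8.

Step 5
Reactants: 5 diol
Product: 6 (6R)-6-[3-(tert-butyldimethylsilyloxy)propyl]-5-(hydroxymethyl)-4,4-dimethoxy-2,6-dimethylcyclohex-2-en-1-one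
Conditions: TBSCl (1.05 equiv), imidazole, CH2Cl2, −20 °C
Reagents that add atoms: tert-butyldimethylsilyl chloride, CC(C)(C)[Si](C)(C)Cl
Why: Sterically selective silylation: the chain hydroxyl reacts, whereas the hydroxymethyl group flanked by the quaternary carbon and the ketal does not.

Step 6
Reactants: 7 ethyl (E)-3-(4,4,5,5-tetramethyl-1,3,2-dioxaborolan-2-yl)prop-2-enoate
Product: 8 (E)-3-(4,4,5,5-tetramethyl-1,3,2-dioxaborolan-2-yl)prop-2-enoic acid
Conditions: LiOH, THF/H2O, 0 °C; then 1 M HCl to pH 3
Reagents that add atoms: lithium hydroxide, [Li+].[OH-]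
Why: Ester saponification that should leave the pinacol boronate and the E geometry intact.

Step 7
Reactants: 6 primary alcohol; 8 boryl acrylic acid
Product: 9 (E)-3-(pinacolboryl)acrylate ester of 6
Conditions: EDC, DMAP (cat.), CH2Cl2, 0 °C to rt
Reagents that add atoms: none
Why: Steglich-type carbodiimide esterification of the hindered primary alcohol, which installs the tethered dienophile.

Step 8
Reactants: 9 ketal ester
Product: 11 tricyclic boronate lactone (bicyclo[2.2.2]octenone with a methyl enol ether bridge and a fused γ-lactone), via methoxy dienone 10 (not isolated)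
Conditions: TMSOTf, i-Pr2NEt, CH2Cl2, −20 to 0 °C; then toluene, BHT, 120 °C
Reagents that add atoms: none
Why: Silyl-triflate-mediated loss of methanol from the ketal gives the 4-methoxycyclohexa-2,4-dienone (the saturated quaternary carbon blocks aromatization and sigmatropic shifts), which undergoes an ester-tethered intramolecular Diels–Alder reaction; the tether fixes the regiochemistry, the acrylate should add to the dienone face carrying the methyl group (anti to the longer chain) with the lactone carbonyl endo and clear of that methyl, and the E alkene places boron trans to the carbonyl, which sets both bridgeheads and both lactone-bridge carbons.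

Step 9
Reactants: 11 tricyclic boronate lactone
Product: 13 keto diol (methylene-bridge ketone; secondary alcohol syn to the ketone bridge; free 3-hydroxypropyl chain), via hydroxy enol ether 12 (not isolated)
Conditions: NaBO3·4H2O, THF/H2O, rt; then 2 M HCl, THF, rt
Reagents that add atoms: sodium perborate, [Na+].[O-]B1OO1; water, O
Why: Oxidation of the secondary alkylboronate with retention gives the alcohol syn to the ketone bridge, and aqueous acid then hydrolyses the methyl enol ether to the ketone and removes the silyl ether.

Step 10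
Reactants: 13 keto diol
Product: 14 methylene diol (exocyclic C=CH2 on the methylene bridge)
Conditions: Zn, CH2Br2, TiCl4, THF/CH2Cl2, 0 °C to rt
Reagents that add atoms: dibromomethane, BrCBr
Why: Takai–Lombardo methylenation, non-basic and therefore safe for the β-hydroxy carbonyl units, selective for the less hindered ketone because the other is flanked by two quaternary carbons; the lactone is inert.

Step 11
Reactants: 14 methylene diol
Product: 15 aldehyde (3-oxopropyl chain)
Conditions: TEMPO (10 mol %), PhI(OAc)2, CH2Cl2, rt
Reagents that add atoms: none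
Why: Oxoammonium (TEMPO) oxidation, selective for the primary alcohol over the hindered secondary one.

Step 12
Reactants: 16 methyl 2-(phenylsulfanyl)acetate; 17 2,3-dibromoprop-1-ene
Product: 18 methyl 4-bromo-2-(phenylsulfanyl)pent-4-enoate (racemic)
Conditions: LiN(i-Pr)2, THF, −78 °C; then 17, −78 to 0 °C
Reagents that add atoms: none
Why: Ester enolate alkylation at the allylic bromide (the vinylic bromide is inert); the sulfide is the latent unsaturation of the final lactone.

Step 13
Reactants: 15 aldehyde; 18 vinyl bromide
Product: 19 allylic alcohol (mixture of diastereomers)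
Conditions: CrCl2 (4 equiv), NiCl2 (2 mol %), DMSO, rt
Reagents that add atoms: none
Why: Nozaki–Hiyama–Kishi coupling; the alkenylchromium reagent adds to the aldehyde only and tolerates ketone, lactone, ester, sulfide and free hydroxyl.

Step 14
Reactants: 19 allylic alcohol
Product: 20 α-methylene ketone (enone)
Conditions: MnO2, CH2Cl2, rt
Reagents that add atoms: none
Why: MnO2 oxidation, selective for the allylic alcohol over the saturated secondary alcohol and the sulfide.

Step 15
Reactants: 20 enone
Product: 21 (Z)-2-(triethylsilyloxy)-1,3-diene with the secondary alcohol as its triethylsilyl ether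
Conditions: TESOTf (2.5 equiv), Et3N, CH2Cl2, −78 to −20 °C
Reagents that add atoms: triethylsilyl triflate, CC[Si](CC)(CC)OS(=O)(=O)C(F)(F)F
Why: Soft enolization at the only α-CH2 of the enone gives the cross-conjugated 2-silyloxy diene as the Z enol ether, so the tether sits on the outside of the diene; the alcohol is silylated in the same operation.

Step 16
Reactants: 21 silyl dienol ether
Product: 22 pentacyclic silyl enol ether (cyclohexene cis-fused to the new cyclopentane on the cage)
Conditions: toluene (0.01 M), BHT, 190 °C, sealed silylated tube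
Reagents that add atoms: none
Why: Concerted, thermally allowed [4+2] cycloaddition in which the terminal CH2 of the 2-silyloxy diene bonds to the exocyclic CH2 and the chain-bearing diene terminus bonds to the disubstituted alkene carbon; the closest known reaction type is the type 1 intramolecular Diels–Alder reaction of 1,3,8-nonatrienes carrying a 2-silyloxy diene and an unactivated alkene. The cyclohexene closes as the six-membered cycloaddition ring and the cyclopentane closes in the fused mode through the three-atom tether (CH2, quaternary C–Me, bridgehead), the only mode so short a tether allows, which also fixes the regiochemistry. The new quaternary carbon is controlled by the cage, because the diene can reach only the alkene face turned toward the ketone bridge. The ring-fusion CH is controlled by the transition-state geometry: the diene should stack over the bridgehead side of the alkene (tether endo) instead of entering the cleft between the ketone and methylene bridges, which gives the cis ring fusion with its hydrogen syn to the cage CH2. The selectivity needed is this cis fusion, together with cycloaddition before thermal loss of the enol ether, and the rigid 1,3-disposition of chain and methylene on the cage raises the effective molarity to offset the missing activation. The enol ether double bond ends regiospecifically between the oxygen-bearing carbon and the chain-bearing carbon, as step 17 requires.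

Step 17
Reactants: 22 pentacyclic silyl enol ether
Product: 24 spiro δ-lactone ketone with α-phenylsulfanyl lactone and free secondary alcohol, via aldol adduct 23 (not isolated)
Conditions: acetone, TiCl4, CH2Cl2, −78 °C to rt; then 1 M HCl, THF, rt
Reagents that add atoms: acetone, CC(C)=O
Why: Mukaiyama aldol addition of the regiodefined tetrasubstituted silyl enol ether to titanium-activated acetone; axial attack on the outer face of the cyclohexene, anti to the bridgehead CH2O group that shields the inner face, should set the spiro quaternary carbon, after which the tertiary alkoxide lactonizes onto the methyl ester (six-membered ring, gem-dialkyl effect) and the acidic work-up removes the silyl ether.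

Step 18
Reactants: 24 spiro lactone ketone
Product: 25 tertiary methyl carbinol
Conditions: MeMgBr, CeCl3, THF, −78 °C
Reagents that add atoms: methylmagnesium bromide, C[Mg]Br
Why: 1,2-addition of the non-basic methylcerium reagent, expected to prefer the ketone over the lactones and over the cage ketone flanked by two quaternary carbons; equatorial attack from the outer face (the axial path is blocked 1,3 by the bridgehead and its CH2O group) should give the axial tertiary alcohol.

Step 19
Reactants: 25 tertiary methyl carbinol
Product: 27 target CNP0360620.3, via sulfoxide 26 (not isolated)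
Conditions: mCPBA (1.0 equiv), CH2Cl2, −78 °C; then toluene, CaCO3, 100 °C
Reagents that add atoms: none
Why: Sulfide oxidation followed by thermal syn-elimination of the sulfoxide (sulfoxide pyrolysis) toward the only β-hydrogens gives the α,β-unsaturated δ-lactone; no other alkene or oxidizable group competes.

**Compound list**

1 | 4-methoxy-2,3,6-trimethylphenol | COc1cc(C)c(O)c(C)c1C | starting material
2 | 4,4-dimethoxy-2,3,6-trimethylcyclohexa-2,5-dien-1-one | COC1(OC)C=C(C)C(=O)C(C)=C1C | intermediate
3 | allyl 4,4-dimethoxy-2,6-dimethyl-3-methylidenecyclohexa-1,5-dien-1-yl carbonate | C=CCOC(=O)OC1=C(C)C(=C)C(OC)(OC)C=C1C | intermediate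
4 | (6R)-6-allyl-4,4-dimethoxy-2,6-dimethyl-5-methylidenecyclohex-2-en-1-one | C=CC[C@@]1(C)C(=O)C(C)=CC(OC)(OC)C1=C | intermediate
5 | (6R)-5-(hydroxymethyl)-6-(3-hydroxypropyl)-4,4-dimethoxy-2,6-dimethylcyclohex-2-en-1-one, C5 epimers | OCCC[C@@]1(C)C(=O)C(C)=CC(OC)(OC)C1CO | intermediate
6 | (6R)-6-[3-(tert-butyldimethylsilyloxy)propyl]-5-(hydroxymethyl)-4,4-dimethoxy-2,6-dimethylcyclohex-2-en-1-one | CC(C)(C)[Si](C)(C)OCCC[C@@]1(C)C(=O)C(C)=CC(OC)(OC)C1CO | intermediate
7 | ethyl (E)-3-(4,4,5,5-tetramethyl-1,3,2-dioxaborolan-2-yl)prop-2-enoate | CCOC(=O)/C=C/B1OC(C)(C)C(C)(C)O1 | starting material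
8 | (E)-3-(4,4,5,5-tetramethyl-1,3,2-dioxaborolan-2-yl)prop-2-enoic acid | OC(=O)/C=C/B1OC(C)(C)C(C)(C)O1 | intermediate
9 | (E)-3-(pinacolboryl)acrylate of the hydroxymethyl group of 6 | CC(C)(C)[Si](C)(C)OCCC[C@@]1(C)C(=O)C(C)=CC(OC)(OC)C1COC(=O)/C=C/B2OC(C)(C)C(C)(C)O2 | intermediate
10 | (6R)-4-methoxy-2,6-dimethyl-6-(3-silyloxypropyl)cyclohexa-2,4-dien-1-one carrying the (E)-borylacryloyloxymethyl group at C5 | COC1=C(COC(=O)/C=C/B2OC(C)(C)C(C)(C)O2)[C@@](C)(CCCO[Si](C)(C)C(C)(C)C)C(=O)C(C)=C1 | intermediate
11 | tricyclic boronate lactone: bicyclo[2.2.2]octenone with methyl enol ether bridge; ketone-bridge methyl syn to the lactone bridge and silyloxypropyl chain syn to the enol ether bridge; lactone carbonyl carbon syn to the enol ether bridge; boron syn to the ketone bridge | COC1=C[C@]2(C)C(=O)[C@](C)(CCCO[Si](C)(C)C(C)(C)C)[C@]13COC(=O)[C@@H]3[C@H]2B4OC(C)(C)C(C)(C)O4 | intermediate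
12 | corresponding secondary alcohol (hydroxyl syn to the ketone bridge), enol ether and silyl ether intact | COC1=C[C@]2(C)C(=O)[C@](C)(CCCO[Si](C)(C)C(C)(C)C)[C@]13COC(=O)[C@@H]3[C@H]2O | intermediate
13 | keto diol: methylene-bridge ketone, 3-hydroxypropyl chain, secondary alcohol, same relative configuration | O=C1C[C@]2(C)C(=O)[C@](C)(CCCO)[C@]13COC(=O)[C@@H]3[C@H]2O | intermediate
14 | methylene diol: exocyclic C=CH2 in place of the methylene-bridge ketone | C=C1C[C@]2(C)C(=O)[C@](C)(CCCO)[C@]13COC(=O)[C@@H]3[C@H]2O | intermediate
15 | aldehyde from oxidation of the chain alcohol of 14 | C=C1C[C@]2(C)C(=O)[C@](C)(CCC=O)[C@]13COC(=O)[C@@H]3[C@H]2O | intermediate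
16 | methyl 2-(phenylsulfanyl)acetate | COC(=O)CSc1ccccc1 | starting material
17 | 2,3-dibromoprop-1-ene | C=C(Br)CBr | starting material
18 | methyl 4-bromo-2-(phenylsulfanyl)pent-4-enoate, racemic | COC(=O)C(CC(Br)=C)Sc1ccccc1 | intermediate
19 | allylic alcohol from coupling of 15 and 18, diastereomer mixture | C=C1C[C@]2(C)C(=O)[C@](C)(CCC(O)C(=C)CC(Sc4ccccc4)C(=O)OC)[C@]13COC(=O)[C@@H]3[C@H]2O | intermediate
20 | α-methylene ketone from 19 | C=C1C[C@]2(C)C(=O)[C@](C)(CCC(=O)C(=C)CC(Sc4ccccc4)C(=O)OC)[C@]13COC(=O)[C@@H]3[C@H]2O | intermediate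
21 | (Z)-2-(triethylsilyloxy)-1,3-diene of 20, secondary alcohol as triethylsilyl ether | C=C1C[C@]2(C)C(=O)[C@](C)(C/C=C(\O[Si](CC)(CC)CC)C(=C)CC(Sc4ccccc4)C(=O)OC)[C@]13COC(=O)[C@@H]3[C@H]2O[Si](CC)(CC)CC | intermediate
22 | pentacyclic silyl enol ether: cyclohexene cis-fused to the new cyclopentane, ring-fusion hydrogen syn to the cage CH2, ester side chain on the enol ether carbon | CC[Si](CC)(CC)OC1=C(CC(Sc2ccccc2)C(=O)OC)CC[C@]23C[C@]4(C)C(=O)[C@](C)(C[C@@H]12)[C@]35COC(=O)[C@@H]5[C@H]4O[Si](CC)(CC)CC | intermediate
23 | aldol adduct: ring ketone with quaternary α-carbon bearing the 2-hydroxyprop-2-yl group (syn to the ring-fusion hydrogen) and the ester side chain | COC(=O)C(Sc1ccccc1)C[C@@]2(C(C)(C)O)CC[C@]34C[C@]5(C)C(=O)[C@](C)(C[C@H]3C2=O)[C@]46COC(=O)[C@@H]6[C@H]5O[Si](CC)(CC)CC | intermediate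
24 | spiro δ-lactone (saturated, α-phenylsulfanyl) with ring ketone and free secondary alcohol | CC1(C)OC(=O)C(Sc5ccccc5)C[C@]12CC[C@]13C[C@]4(C)C(=O)[C@](C)(C[C@H]1C2=O)[C@]31COC(=O)[C@@H]1[C@H]4O | intermediate
25 | tertiary methyl carbinol from 24, hydroxyl anti to the ring-fusion hydrogen | CC1(C)OC(=O)C(Sc5ccccc5)C[C@]12CC[C@]13C[C@]4(C)C(=O)[C@](C)(C[C@H]1[C@@]2(C)O)[C@]31COC(=O)[C@@H]1[C@H]4O | intermediate
26 | sulfoxide of 25 | CC1(C)OC(=O)C(S(=O)c5ccccc5)C[C@]12CC[C@]13C[C@]4(C)C(=O)[C@](C)(C[C@H]1[C@@]2(C)O)[C@]31COC(=O)[C@@H]1[C@H]4O | intermediate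
27 | CNP0360620.3 | CC1(C)OC(=O)C=C[C@]12CC[C@]13C[C@]4(C)C(=O)[C@](C)(C[C@H]1[C@@]2(C)O)[C@]31COC(=O)[C@@H]1[C@H]4O | target

**Totals.** 19 steps in all; the longest linear sequence is 17 steps (steps 1–5, 7–11, 13–19).

**Steps most likely to fail and their fallbacks**

1. Step 16 (intramolecular Diels–Alder). The unactivated methylene may not engage the diene before the silyl dienol ether degrades, or the ring fusion may form without facial control. The fallback activates the dienophile tracelessly and makes the same two bonds as a polarity-matched cycloaddition (in effect a double Michael addition). It sets out from keto diol 13. Peterson olefination with lithiated tert-butyl (trimethylsilyl)acetate (LiN(i-Pr)2, THF, −78 °C) would give the exocyclic tert-butyl enoate F1. The conditions of steps 11, 13, 14 and 15 would carry it through the aldehyde F2, the allylic alcohol F3 and the enone F4 to the bis-silylated dienol ether F5. Heating in toluene at 110 °C (or Me2AlCl, CH2Cl2, −40 °C) would give the cycloadduct F6, which carries the ester on the new ring CH. TMSOTf with 2,6-lutidine would cleave the tert-butyl ester to the acid F7. Barton decarboxylation (N-hydroxypyridine-2-thione, DCC; then t-BuSH, visible light) by way of the thiohydroxamate ester F8 would return to the route at 22.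

2. Step 17 (Mukaiyama aldol with acetone). Bond formation between the tetrasubstituted enol carbon and a ketone may stall for steric reasons, or the adduct may revert by retro-aldol cleavage before it lactonizes. The fallback sets out from 22. C-acylation with acetyl chloride and ZnCl2 (CH2Cl2, 0 °C), using the small linear acylium electrophile, would give the 1,3-diketone F9. Excess MeMgBr/CeCl3 (THF, −78 °C) would add to both ketones to give the diol ester F10, the ring ketone being attacked from the outer face as in step 18. Camphorsulfonic acid in toluene at 50 °C would lactonize the side-chain tertiary alcohol and remove the silyl ether, coming back to the route at 25.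

3. Step 18 (methyl addition). The reagent may attack a lactone carbonyl or enolize the α-sulfanyl lactone in competition with addition to the hindered ketone. The fallback sets out from 24. Corey–Chaykovsky epoxidation with dimethylsulfonium methylide (Me3S+ I−, KN(SiMe3)2, THF, −10 °C), to which ester carbonyls are inert and which delivers the methylene from the outer face, would give the spiro-epoxide F11. Opening at the CH2 with sodium benzeneselenolate ((PhSe)2, NaBH4, EtOH, 0 °C) would give the hydroxy selenide F12. Radical deselenation (Bu3SnH, AIBN, toluene, 80 °C) would come back to the route at 25.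

**Further compounds**

F1 | step 16 | exocyclic tert-butyl enoate diol from 13 | CC(C)(C)OC(=O)C=C1C[C@]2(C)C(=O)[C@](C)(CCCO)[C@]13COC(=O)[C@@H]3[C@H]2O
F2 | step 16 | aldehyde from F1 | CC(C)(C)OC(=O)C=C1C[C@]2(C)C(=O)[C@](C)(CCC=O)[C@]13COC(=O)[C@@H]3[C@H]2O
F3 | step 16 | allylic alcohol from F2 and 18 | CC(C)(C)OC(=O)C=C1C[C@]2(C)C(=O)[C@](C)(CCC(O)C(=C)CC(Sc4ccccc4)C(=O)OC)[C@]13COC(=O)[C@@H]3[C@H]2O
F4 | step 16 | enone from F3 | CC(C)(C)OC(=O)C=C1C[C@]2(C)C(=O)[C@](C)(CCC(=O)C(=C)CC(Sc4ccccc4)C(=O)OC)[C@]13COC(=O)[C@@H]3[C@H]2O
F5 | step 16 | bis-silylated dienol ether from F4 | CC(C)(C)OC(=O)C=C1C[C@]2(C)C(=O)[C@](C)(C/C=C(\O[Si](CC)(CC)CC)C(=C)CC(Sc4ccccc4)C(=O)OC)[C@]13COC(=O)[C@@H]3[C@H]2O[Si](CC)(CC)CC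
F6 | step 16 | cycloadduct with tert-butyl ester on the new ring CH | CC[Si](CC)(CC)OC1=C(CC(Sc2ccccc2)C(=O)OC)CC(C(=O)OC(C)(C)C)[C@]23C[C@]4(C)C(=O)[C@](C)(C[C@@H]12)[C@]35COC(=O)[C@@H]5[C@H]4O[Si](CC)(CC)CC
F7 | step 16 | carboxylic acid from F6 | CC[Si](CC)(CC)OC1=C(CC(Sc2ccccc2)C(=O)OC)CC(C(=O)O)[C@]23C[C@]4(C)C(=O)[C@](C)(C[C@@H]12)[C@]35COC(=O)[C@@H]5[C@H]4O[Si](CC)(CC)CC
F8 | step 16 | thiohydroxamate (Barton) ester of F7 | CC[Si](CC)(CC)OC1=C(CC(Sc2ccccc2)C(=O)OC)CC(C(=O)ON6C=CC=CC6=S)[C@]23C[C@]4(C)C(=O)[C@](C)(C[C@@H]12)[C@]35COC(=O)[C@@H]5[C@H]4O[Si](CC)(CC)CC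
F9 | step 17 | 1,3-diketone from C-acetylation of 22 | COC(=O)C(Sc1ccccc1)C[C@@]2(C(C)=O)CC[C@]34C[C@]5(C)C(=O)[C@](C)(C[C@H]3C2=O)[C@]46COC(=O)[C@@H]6[C@H]5O[Si](CC)(CC)CC
F10 | step 17 | diol ester from double methyl addition to F9 | COC(=O)C(Sc1ccccc1)C[C@@]2(C(C)(C)O)CC[C@]34C[C@]5(C)C(=O)[C@](C)(C[C@H]3[C@@]2(C)O)[C@]46COC(=O)[C@@H]6[C@H]5O[Si](CC)(CC)CC
F11 | step 18 | spiro-epoxide from 24 | CC1(C)OC(=O)C(Sc5ccccc5)C[C@]12CC[C@]13C[C@]4(C)C(=O)[C@](C)(C[C@H]1[C@]26CO6)[C@]31COC(=O)[C@@H]1[C@H]4O
F12 | step 18 | hydroxy selenide from F11 | CC1(C)OC(=O)C(Sc5ccccc5)C[C@]12CC[C@]13C[C@]4(C)C(=O)[C@](C)(C[C@H]1[C@@]2(C[Se]c6ccccc6)O)[C@]31COC(=O)[C@@H]1[C@H]4O
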